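**Plan** (prostanoid numbering: C1 = ester carbon, ring = C8–C12, C20 = end of the octenyl chain)
1. Retrosynthetic cuts, in order: O12–acetyl; C6–C7 (Heck); C10–Cl back to a C10 enol (via its triflate); then the ring bonds C9–C10 and C8–C12 together.
2. Enabling feature: the ring C8–C9–C10–C11–C12 is a cross-conjugated 5-alkylidene-cyclopent-2-enone. C7=C8–C9(=O) is the footprint of an alkoxyallene C7=C8=C9–OR, and C10–C11–C12 (carbonyl level at C10, oxygen at C12) that of a β-oxyacryloyl unit. The ring is therefore the closed form of a pentadienyl cation C8···C12, the same C8–C12 4π closure by which these marine prostanoids are thought to arise from an allene oxide.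
3. Forward: allenyl glycoside 5 (C7–C9; from L- or D-glucal and propargyl alcohol) and β-silyloxy enamide 12 (C10–C20; from (Z)-non-3-en-1-ol) are joined and cyclised in one flask, giving the only ring. Then C10–OH → OTf → Cl, Heck coupling of the exocyclic C7 methylene with iodide 20 (C1–C6), desilylation, acetylation.
4. Stereochemistry: C12, the only stereocentre, is set in the key step by the sense of conrotation that the sugar auxiliary imposes on the (Z)-enol ether. 14Z comes from (Z)-non-3-en-1-ol, 5E from hydrozirconation, 7E from the Heck β-hydride elimination.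

Key step: step 7

Assumption: one enantiomer of the α-pyranosyl auxiliary is taken to direct C8 to the Si face of C12 (priorities O > C11 > C13) of the (2Z)-enol ether 12, which gives 12R; face and enol-ether geometry are coupled, so that enantiomer is fixed in a first screen on the (2Z)-enol ether.

**Route**

Step 1
Reactants: 1 L- or D-glucal
Product: 2 3,4,6-tri-O-methyl-(L or D)-glucal
Conditions: NaH, MeI, DMF, 0 °C → rt
Reagents that add atoms: iodomethane, CI
Why: Threefold Williamson etherification; the glycal enol ether and the three stereocentres are inert to NaH/MeI.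

Step 2
Reactants: 2 3,4,6-tri-O-methyl-(L or D)-glucal, 3 propargyl alcohol
Product: 4 prop-2-yn-1-yl 2-deoxy-3,4,6-tri-O-methyl-α-(L or D)-arabino-hexopyranoside
Conditions: PPh3·HBr (cat.), CH2Cl2, rt
Reagents that add atoms: none
Why: Acid-catalysed hydroalkoxylation of the glycal (2-deoxyglycosylation): C2 protonation gives the oxocarbenium ion, which the alcohol should capture axially under anomeric control to set the α-configured C1'.

Step 3
Reactants: 4 prop-2-yn-1-yl 2-deoxy-3,4,6-tri-O-methyl-α-(L or D)-arabino-hexopyranoside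
Product: 5 propa-1,2-dien-1-yl 2-deoxy-3,4,6-tri-O-methyl-α-(L or D)-arabino-hexopyranoside
Conditions: KOtBu (cat.), THF, rt
Reagents that add atoms: none
Why: Base-catalysed propargyl-to-allenyl ether prototropic isomerisation, driven by conjugation of the allene with oxygen.

Step 4
Reactants: 6 (3Z)-non-3-en-1-ol
Product: 7 (3Z)-non-3-enoic acid
Conditions: CrO3, H2SO4, acetone/H2O, 0 °C
Reagents that add atoms: water, O
Why: Jones oxidation through the aldehyde hydrate; the acidic medium at 0 °C should leave the β,γ-(Z)-alkene in place.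

Step 5
Reactants: 7 (3Z)-non-3-enoic acid, 8 Meldrum's acid, 9 morpholine
Product: 11 (5Z)-1-(morpholin-4-yl)undec-5-ene-1,3-dione, via acyl Meldrum's acid 10 (not isolated)
Conditions: DCC, DMAP, CH2Cl2, 0 °C → rt; then 9, toluene, 100 °C
Reagents that add atoms: none
Why: Carbodiimide C-acylation of Meldrum's acid, then thermal fragmentation (loss of acetone and CO2) to an acylketene that morpholine traps as the β-keto amide.

Step 6
Reactants: 11 (5Z)-1-(morpholin-4-yl)undec-5-ene-1,3-dione
Product: 12 (2Z,5Z)-3-[(tert-butyldimethylsilyl)oxy]-1-(morpholin-4-yl)undeca-2,5-dien-1-one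
Conditions: NaH, THF, 0 °C; TBSCl, 0 °C → rt
Reagents that add atoms: tert-butyldimethylsilyl chloride, CC(C)(C)[Si](C)(C)Cl
Why: O-Silylation of the sodium chelate of the β-dicarbonyl on the ketone oxygen (amide conjugation retained); the U-shaped chelate should give the (2Z)-enol ether, silyloxy cis to the amide carbonyl.

Step 7
Reactants: 5 propa-1,2-dien-1-yl 2-deoxy-3,4,6-tri-O-methyl-α-(L or D)-arabino-hexopyranoside, 12 (2Z,5Z)-3-[(tert-butyldimethylsilyl)oxy]-1-(morpholin-4-yl)undeca-2,5-dien-1-one
Product: 16 (4R)-4-[(tert-butyldimethylsilyl)oxy]-2-hydroxy-5-methylidene-4-[(2Z)-oct-2-en-1-yl]cyclopent-2-en-1-one, via lithioallene 13 (not isolated), via hemiaminal lithium alkoxide 14 (not isolated), via allenyl ketone 15 (not isolated)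
Conditions: 5 (of the handedness required for 12R), n-BuLi, THF, −78 °C; then 12, −78 °C; then HCl, EtOH, −78 → −40 °C
Reagents that add atoms: none
Why: Proposed new method: lithiation of 5 at C9 and 1,2-addition to the amide carbonyl (C10) give hemiaminal 14, which on acidification collapses to the cross-conjugated ketone 15; O-protonation gives a 3-hydroxypentadienyl cation over C8–C9–C10–C11–C12 that closes C8–C12 by 4π-conrotatory electrocyclisation, after which the C9 oxocarbenium ion expels the pyranosyl cation (captured by ethanol) to leave the C9 ketone and the C10 enol. The closest known reaction is the allenyl ether Nazarov cyclopentannelation of α,β-unsaturated morpholine amides with traceless pyranosyl auxiliaries; the new element is the β-silyloxy (vinylogous carbamate) partner, which makes the cation terminus C12 an oxocarbenium-type centre and delivers an oxygenated quaternary carbon. The only ring (C8–C9–C10–C11–C12) is closed by the electrocyclic step, formally 5-endo-trig, while C9–C10 is the intermolecular acylation bond. C12 is set by the sense of conrotation, controlled by the α-pyranosyl group on O9 acting on the fixed (Z) geometry of C11=C12 (silyloxy inside, octenyl outside), so that C8 bonds to the Si face of C12. The step needs addition to beat deprotonation at the doubly allylic C13 (fast amide addition at −78 °C), C-cyclisation to beat solvolysis of the allenyl and silyl enol ethers (release of allene strain, anhydrous acid, low temperature), and retention of the enol-ether geometry until closure (closure at −78 °C from the s-cis,s-cis cation).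

Step 8
Reactants: 16 (4R)-4-[(tert-butyldimethylsilyl)oxy]-2-hydroxy-5-methylidene-4-[(2Z)-oct-2-en-1-yl]cyclopent-2-en-1-one
Product: 17 (3R)-3-[(tert-butyldimethylsilyl)oxy]-4-methylidene-3-[(2Z)-oct-2-en-1-yl]-5-oxocyclopent-1-en-1-yl trifluoromethanesulfonate
Conditions: Tf2O, 2,6-lutidine, CH2Cl2, −78 °C
Reagents that add atoms: trifluoromethanesulfonic anhydride, O=S(=O)(OS(=O)(=O)C(F)(F)F)C(F)(F)F
Why: O-Sulfonylation of the acidic C10 enol (diosphenol); the hindered base should spare the exocyclic enone.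

Step 9
Reactants: 17 (3R)-3-[(tert-butyldimethylsilyl)oxy]-4-methylidene-3-[(2Z)-oct-2-en-1-yl]-5-oxocyclopent-1-en-1-yl trifluoromethanesulfonate
Product: 18 (4R)-4-[(tert-butyldimethylsilyl)oxy]-2-chloro-5-methylidene-4-[(2Z)-oct-2-en-1-yl]cyclopent-2-en-1-one
Conditions: Ni(cod)2 (cat.), LiCl, DMA/THF, rt
Reagents that add atoms: lithium chloride, [Li+].[Cl-]
Why: Nickel-catalysed halogenation of an enol triflate: oxidative addition into C10–OTf, triflate-for-chloride exchange at nickel and C–Cl bond formation; C12 is not involved.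

Step 10
Reactants: 19 methyl hex-5-ynoate
Product: 20 methyl (5E)-6-iodohex-5-enoate
Conditions: Cp2Zr(H)Cl, THF, rt; then I2, 0 °C
Reagents that add atoms: iodine, II
Why: Hydrozirconation (syn addition, zirconium at the terminal carbon) and iodinolysis with retention should give the (E)-alkenyl iodide; the alkyne reacts faster than the ester.

Step 11
Reactants: 18 (4R)-4-[(tert-butyldimethylsilyl)oxy]-2-chloro-5-methylidene-4-[(2Z)-oct-2-en-1-yl]cyclopent-2-en-1-one, 20 methyl (5E)-6-iodohex-5-enoate
Product: 21 methyl (5E,7E,12R,14Z)-12-[(tert-butyldimethylsilyl)oxy]-10-chloro-9-oxoprosta-5,7,10,14-tetraen-1-oate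
Conditions: Pd(OAc)2 (cat.), Bu4NCl, NaHCO3, DMF, rt → 40 °C
Reagents that add atoms: none
Why: Heck reaction: the alkenylpalladium iodide from 20 adds syn across the exocyclic C8=C7 bond with carbon to the terminal C7, and since C8 has no other β-hydrogen (C12 quaternary, C9 carbonyl) syn β-hydride elimination can only re-form C7=C8, expected with the new chain anti to the C9 carbonyl (7E) as in Heck reactions of α-methylene carbonyl compounds, the 5E geometry of 20 being retained.

Step 12
Reactants: 21 methyl (5E,7E,12R,14Z)-12-[(tert-butyldimethylsilyl)oxy]-10-chloro-9-oxoprosta-5,7,10,14-tetraen-1-oate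
Product: 22 methyl (5E,7E,12R,14Z)-10-chloro-12-hydroxy-9-oxoprosta-5,7,10,14-tetraen-1-oate
Conditions: HF·pyridine, THF, 0 °C → rt
Reagents that add atoms: none
Why: Fluoride-mediated cleavage of the tertiary silyl ether under buffered, non-basic conditions that the cross-conjugated chloro dienone should tolerate.

Step 13
Reactants: 22 methyl (5E,7E,12R,14Z)-10-chloro-12-hydroxy-9-oxoprosta-5,7,10,14-tetraen-1-oate
Product: 23 methyl (5E,7E,12R,14Z)-12-acetoxy-10-chloro-9-oxoprosta-5,7,10,14-tetraen-1-oate (target)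
Conditions: Ac2O, DMAP, Et3N, CH2Cl2, rt
Reagents that add atoms: acetic anhydride, CC(=O)OC(C)=O
Why: DMAP-catalysed acetylation (N-acetylpyridinium transfer) of the tertiary C12 alcohol, with no change at the stereocentre.

**Compound list**

1 | L- or D-glucal (enantiopure; the sugar is drawn without stereodescriptors throughout) | OCC1OC=CC(O)C1O | starting material
2 | 3,4,6-tri-O-methyl-(L or D)-glucal | COCC1OC=CC(OC)C1OC | intermediate
3 | propargyl alcohol | OCC#C | starting material
4 | prop-2-yn-1-yl 2-deoxy-3,4,6-tri-O-methyl-α-(L or D)-arabino-hexopyranoside | COCC1OC(OCC#C)CC(OC)C1OC | intermediate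
5 | propa-1,2-dien-1-yl 2-deoxy-3,4,6-tri-O-methyl-α-(L or D)-arabino-hexopyranoside | COCC1OC(OC=C=C)CC(OC)C1OC | intermediate
6 | (3Z)-non-3-en-1-ol | CCCCC/C=C\CCO | starting material
7 | (3Z)-non-3-enoic acid | CCCCC/C=C\CC(=O)O | intermediate
8 | Meldrum's acid (2,2-dimethyl-1,3-dioxane-4,6-dione) | CC1(C)OC(=O)CC(=O)O1 | starting material
9 | morpholine | C1COCCN1 | starting material
10 | 5-[(3Z)-1-hydroxynon-3-en-1-ylidene]-2,2-dimethyl-1,3-dioxane-4,6-dione (acyl Meldrum's acid, formed in the flask) | CCCCC/C=C\CC(O)=C1C(=O)OC(C)(C)OC1=O | intermediate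
11 | (5Z)-1-(morpholin-4-yl)undec-5-ene-1,3-dione | CCCCC/C=C\CC(=O)CC(=O)N1CCOCC1 | intermediate
12 | (2Z,5Z)-3-[(tert-butyldimethylsilyl)oxy]-1-(morpholin-4-yl)undeca-2,5-dien-1-one | CCCCC/C=C\C/C(O[Si](C)(C)C(C)(C)C)=C/C(=O)N1CCOCC1 | intermediate
13 | 1-lithiopropa-1,2-dien-1-yl 2-deoxy-3,4,6-tri-O-methyl-α-(L or D)-arabino-hexopyranoside (formed in the flask) | COCC1OC(OC([Li])=C=C)CC(OC)C1OC | intermediate
14 | lithium alkoxide of the C10 hemiaminal from 13 and 12, epimers at C10 (formed in the flask) | COCC1OC(OC(=C=C)C(O[Li])(/C=C(/C/C=C\CCCCC)O[Si](C)(C)C(C)(C)C)N2CCOCC2)CC(OC)C1OC | intermediate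
15 | (5Z,8Z)-6-[(tert-butyldimethylsilyl)oxy]-3-[(2-deoxy-3,4,6-tri-O-methyl-α-(L or D)-arabino-hexopyranosyl)oxy]tetradeca-1,2,5,8-tetraen-4-one (formed in the flask) | COCC1OC(OC(=C=C)C(=O)/C=C(/C/C=C\CCCCC)O[Si](C)(C)C(C)(C)C)CC(OC)C1OC | intermediate
16 | (4R)-4-[(tert-butyldimethylsilyl)oxy]-2-hydroxy-5-methylidene-4-[(2Z)-oct-2-en-1-yl]cyclopent-2-en-1-one | CCCCC/C=C\C[C@@]1(O[Si](C)(C)C(C)(C)C)C=C(O)C(=O)C1=C | intermediate
17 | (3R)-3-[(tert-butyldimethylsilyl)oxy]-4-methylidene-3-[(2Z)-oct-2-en-1-yl]-5-oxocyclopent-1-en-1-yl trifluoromethanesulfonate | CCCCC/C=C\C[C@@]1(O[Si](C)(C)C(C)(C)C)C=C(OS(=O)(=O)C(F)(F)F)C(=O)C1=C | intermediate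
18 | (4R)-4-[(tert-butyldimethylsilyl)oxy]-2-chloro-5-methylidene-4-[(2Z)-oct-2-en-1-yl]cyclopent-2-en-1-one | CCCCC/C=C\C[C@@]1(O[Si](C)(C)C(C)(C)C)C=C(Cl)C(=O)C1=C | intermediate
19 | methyl hex-5-ynoate | COC(=O)CCCC#C | starting material
20 | methyl (5E)-6-iodohex-5-enoate | COC(=O)CCC/C=C/I | intermediate
21 | methyl (5E,7E,12R,14Z)-12-[(tert-butyldimethylsilyl)oxy]-10-chloro-9-oxoprosta-5,7,10,14-tetraen-1-oate | CCCCC/C=C\C[C@@]1(O[Si](C)(C)C(C)(C)C)C=C(Cl)C(=O)/C1=C/C=C/CCCC(=O)OC | intermediate
22 | methyl (5E,7E,12R,14Z)-10-chloro-12-hydroxy-9-oxoprosta-5,7,10,14-tetraen-1-oate | CCCCC/C=C\C[C@@]1(O)C=C(Cl)C(=O)/C1=C/C=C/CCCC(=O)OC | intermediate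
23 | methyl (5E,7E,12R,14Z)-12-acetoxy-10-chloro-9-oxoprosta-5,7,10,14-tetraen-1-oate | CCCCC/C=C\C[C@@]1(OC(C)=O)C=C(Cl)C(=O)/C1=C/C=C/CCCC(=O)OC | target

**Step count**

Total steps: 13. Longest linear sequence: 9 steps (1 → 2 → 3 → 7 → 8 → 9 → 11 → 12 → 13; the branch 4 → 5 → 6 → 7 → … is equally long).

**Steps most likely to fail**

1. Step 7 (Proposed new method). What may go wrong:
- the lithioallene deprotonates C13 instead of adding to the amide;
- the silyl group is lost or the allenyl ether is solvolysed before ring closure;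
- rotation about C11–C12 in the delocalised cation, or weak torquoselectivity, erodes the enantiomeric purity;
- silanol is lost by β-elimination from the product.

Fallback (known chemistry only; chirality relay and aldol condensation in place of the annulation): it sets out from 20, which supplies C1–C7, and from a commercial cyclopentenone, and comes back to the route at 21. The ring is taken from commercial (4R)-4-[(tert-butyldimethylsilyl)oxy]cyclopent-2-en-1-one F1, whose stereocentre is relayed to C12 and then destroyed. (Z)-1-Chlorooct-2-ene F2 (from commercial (Z)-oct-2-en-1-ol, NCS/Me2S) is converted into its allylbarium reagent (reactive barium, THF, −78 °C). This should add to the carbonyl group of F1 through its α-terminus, with retention of the Z geometry and anti to the silyloxy group, to give the tertiary alcohol (1S,4R)-4-[(tert-butyldimethylsilyl)oxy]-1-[(2Z)-oct-2-en-1-yl]cyclopent-2-en-1-ol F3. TBAF gives (1S,4R)-1-[(2Z)-oct-2-en-1-yl]cyclopent-2-ene-1,4-diol F4. MnO2 oxidises only the secondary allylic alcohol to (4S)-4-hydroxy-4-[(2Z)-oct-2-en-1-yl]cyclopent-2-en-1-one F5, and TBSOTf/2,6-lutidine gives the silyl ether F6. Nucleophilic epoxidation (H2O2, NaOH, MeOH) gives the epoxy ketone F7; HCl opens it at the α-carbon and dehydrates the chlorohydrin to (4S)-4-[(tert-butyldimethylsilyl)oxy]-2-chloro-4-[(2Z)-oct-2-en-1-yl]cyclopent-2-en-1-one F8. Iodide 20 is formylated (CO, Bu3SnH, cat. Pd(PPh3)4) to methyl (5E)-7-oxohept-5-enoate F9. The lithium enolate of F8 (LDA, THF, −78 °C) and F9 give the aldol F10; mesylation (MsCl, Et3N) gives the mesylate F11, which eliminates with DBU to 21.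

2. Step 9. What may go wrong: reduction of the triflate to the C10–H compound, engagement of the exocyclic enone by low-valent nickel, or conjugate addition of chloride to the methylidene ketone.

Fallback (tin relay instead of direct halide exchange): it sets out from 17 and comes back at 18. Palladium-catalysed stannylation (Me3SnSnMe3, Pd(PPh3)4, LiCl, THF, 60 °C) gives the alkenylstannane (4R)-4-[(tert-butyldimethylsilyl)oxy]-5-methylidene-4-[(2Z)-oct-2-en-1-yl]-2-(trimethylstannyl)cyclopent-2-en-1-one F12, and chlorodestannylation with CuCl2 (THF, rt) gives 18.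

3. Step 11. What may go wrong: oligomerisation of, or base-mediated conjugate addition to, the exocyclic dienone; slow insertion into the 1,1-disubstituted alkene; or β-hydride elimination towards the 7Z isomer.

Fallback (conjugate addition and selenoxide elimination instead of the Heck reaction): it sets out from 18 (with 19 as the chain source) and comes back at 21. Hydrozirconation of 19 gives the (E)-alkenylzirconocene chloride F13, which is added in a copper-catalysed conjugate addition (CuI·SMe2 cat., THF) to C7 of 18. The resulting enolate is trapped at C8 with PhSeCl to give the selenide F14 (mixture at C8). Oxidation (H2O2, CH2Cl2, 0 °C) and syn-elimination of the selenoxide, which can only take a C7 hydrogen, restore C7=C8 and give 21.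

**Further compounds**

F1 | step 7 | (4R)-4-[(tert-butyldimethylsilyl)oxy]cyclopent-2-en-1-one (commercial) | O=C1C=C[C@H](O[Si](C)(C)C(C)(C)C)C1
F2 | step 7 | (2Z)-1-chlorooct-2-ene | CCCCC/C=C\CCl
F3 | step 7 | (1S,4R)-4-[(tert-butyldimethylsilyl)oxy]-1-[(2Z)-oct-2-en-1-yl]cyclopent-2-en-1-ol | CCCCC/C=C\C[C@@]1(O)C=C[C@H](O[Si](C)(C)C(C)(C)C)C1
F4 | step 7 | (1S,4R)-1-[(2Z)-oct-2-en-1-yl]cyclopent-2-ene-1,4-diol | CCCCC/C=C\C[C@@]1(O)C=C[C@H](O)C1
F5 | step 7 | (4S)-4-hydroxy-4-[(2Z)-oct-2-en-1-yl]cyclopent-2-en-1-one | CCCCC/C=C\C[C@@]1(O)C=CC(=O)C1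
F6 | step 7 | (4S)-4-[(tert-butyldimethylsilyl)oxy]-4-[(2Z)-oct-2-en-1-yl]cyclopent-2-en-1-one | CCCCC/C=C\C[C@@]1(O[Si](C)(C)C(C)(C)C)C=CC(=O)C1
F7 | step 7 | 2,3-epoxide of F6 (epoxide configuration not specified) | CCCCC/C=C\C[C@@]1(O[Si](C)(C)C(C)(C)C)C2OC2C(=O)C1
F8 | step 7 | (4S)-4-[(tert-butyldimethylsilyl)oxy]-2-chloro-4-[(2Z)-oct-2-en-1-yl]cyclopent-2-en-1-one | CCCCC/C=C\C[C@@]1(O[Si](C)(C)C(C)(C)C)C=C(Cl)C(=O)C1
F9 | step 7 | methyl (5E)-7-oxohept-5-enoate | COC(=O)CCC/C=C/C=O
F10 | step 7 | aldol adduct of F8 and F9 (mixture at C7 and C8) | CCCCC/C=C\C[C@@]1(O[Si](C)(C)C(C)(C)C)C=C(Cl)C(=O)C1C(O)/C=C/CCCC(=O)OC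
F11 | step 7 | C7 methanesulfonate of F10 | CCCCC/C=C\C[C@@]1(O[Si](C)(C)C(C)(C)C)C=C(Cl)C(=O)C1C(OS(C)(=O)=O)/C=C/CCCC(=O)OC
F12 | step 9 | (4R)-4-[(tert-butyldimethylsilyl)oxy]-5-methylidene-4-[(2Z)-oct-2-en-1-yl]-2-(trimethylstannyl)cyclopent-2-en-1-one | CCCCC/C=C\C[C@@]1(O[Si](C)(C)C(C)(C)C)C=C([Sn](C)(C)C)C(=O)C1=C
F13 | step 11 | chlorobis(cyclopentadienyl)[(1E)-6-methoxy-6-oxohex-1-en-1-yl]zirconium | COC(=O)CCC/C=C/[Zr](Cl)(C1C=CC=C1)C1C=CC=C1
F14 | step 11 | C8 phenylselanyl conjugate adduct of 18 (mixture at C8) | CCCCC/C=C\C[C@@]1(O[Si](C)(C)C(C)(C)C)C=C(Cl)C(=O)C1([Se]c1ccccc1)C/C=C/CCCC(=O)OC
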